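The readings were generated by integration for substances that don't exist, noise included.

- My first reading in Friday's run, at 0.417 d, lies past the moment in question: the left-handed substrate has already lost 12 percentage points of the substrates together, more than the 10% asked about. I must therefore reckon that moment.

common to all: left-handed substrate 0.20 M; right-handed substrate 0.20 M

| flask | coupling partner | protic impurity | free catalyst | remark |
|---|---|---|---|---|
| Friday's | 0.12 M | 0.28 M | 4 mM | run made earlier |
| Sunday's | 0.12 M | 0.44 M | 4 mM | run made earlier |
| flask | 0.120 M | 0.200 M | 4.0 mM |  |

| run | time / d | left-handed product / % | left-handed substrate / % |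
|---|---|---|---|
| Friday's | 0.417 | 12.2 | 37.7 |
| Friday's | 0.625 | 13.7 | 36.4 |
| Friday's | 0.833 | 14.1 | 35.5 |
| Friday's | 1.25 | 14.2 | 34.9 |
| Friday's | 2.08 | 15.0 | 35.0 |
| Friday's | 3.00 | 15.1 | 34.4 |
| Friday's | 5.00 | 15.6 | 35.0 |
| Sunday's | 0.250 | 10.1 | 40.8 |
| Sunday's | 0.833 | 12.8 | 37.5 |
| Sunday's | 1.25 | 13.0 | 36.8 |
| Sunday's | 2.08 | 13.2 | 36.7 |
| Sunday's | 3.00 | 13.3 | 37.1 |
| Sunday's | 4.00 | 13.2 | 36.6 |
| Sunday's | 5.00 | 12.6 | 37.0 |

(each reading ± 0.3 percentage points)

- free catalyst is single-handed; left-handed substrate and right-handed substrate are mirror images of each other, charged as a racemate, each of them at the stated concentration
- the analysis behind the earlier runs scatters by 0.3 percentage points, standard deviation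
- steps under discussion: coupling partner + free catalyst + left-handed substrate -> free catalyst + left-handed product; coupling partner + protic impurity -> quenched reagent; coupling partner + free catalyst -> spent catalyst; coupling partner + free catalyst + right-handed substrate -> free catalyst + right-handed product
- no earlier run changes the charge of free catalyst; that part of a forecast is a guess
- no earlier run changes the charge of coupling partner; that part of a forecast is a guess

- apparent order in free catalyst when 10% of the left-handed substrate and right-handed substrate together are converted (percent change of the rate of making left-handed product for one percent more free catalyst charged)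
- apparent order in coupling partner when 10% of the left-handed substrate and right-handed substrate together are converted (percent change of the rate of making left-handed product for one percent more coupling partner charged)

- The next rung is the stall: Friday's left-handed substrate reads 34.9% at 1.25 d and 35.0% at 5.00 d, a difference within the scatter.
- The coupling partner is the limiting reagent, since its charge covers 30.0% of the substrates together.
- The quench works on the same rung: Sunday's run, with more protic impurity, stalls at 13.3% left-handed product against Friday's 15.1%.
- For the new flask I carry one quantity, the partner's reserve, the fraction of its charge that the products leave at the chosen conversion: 66.7%.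
- With the quench set aside, products take a fixed amount at fixed conversion, so one percent more charge raises what is left by 1.50 percent. I commit to that as a floor for the order in coupling partner.
- The quench lowers the reserve and so raises that order. More free catalyst reaches the same conversion sooner and gives the quench less time, so I put its order above one.
- The forecast gives 1.8 (1.6 to 2.05) for the coupling partner and 1.2 (1.08 to 1.45) for free catalyst, “slightly more if the catalyst dies”.

    coupling partner + free catalyst + left-handed substrate → free catalyst + left-handed product (k = 147 M⁻² h⁻¹)
    coupling partner + protic impurity → quenched reagent (k = 0.181 M⁻¹ h⁻¹)
    coupling partner + free catalyst → spent catalyst (k = 0.402 M⁻¹ h⁻¹)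
    coupling partner + free catalyst + right-handed substrate → free catalyst + right-handed product (k = 59.6 M⁻² h⁻¹)

- The flask gives 1.7 in coupling partner, above the 1.50 from my reserve, and 1.3 in free catalyst, with 89.7% of the catalyst still free at 0.123 d. At the start of the flask, the path to left-handed product uses coupling partner 2.5 times as fast as the path to right-handed product. At 6.00 d the flask holds 0% of its coupling partner and 73.6% of its catalyst as free catalyst.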